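**Plan**

- Feature (labdane numbering): rings A (C1–C5, C10) and B (C5–C10) are cis-fused, with H5, the C20 methyl on C10, the ester carbon C19 on C4 and C11 on C9 all on one face, next to an exocyclic C8=C17 methylene. This is the pattern that anti addition across Z alkenes of an open chain leaves behind.
- Retrosynthesis: put an oxygen back on C3, then cut C4–C5 and C9–C10 together (epoxide-initiated, allylsilane-terminated cation–olefin bicyclisation). Before that cut C12–C13 (B-alkyl Suzuki), C11–C12 (Wittig), C8–C17 (carbocupration), C9–C11 (acylation), C6–C7 (propargyl alkylation) and C3=C4 (Still–Gennari).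
- Forward: neryl acetate supplies the Z C5=C10 alkene; the chain grows at C6, the far terminus is rebuilt as a Z allylic alcohol and epoxidised, the alkyne becomes the allylsilane and a diene, and the finished side chain is coupled on. Ring A and ring B then close in one step, followed by C3 deoxygenation and oxidation of C19 to the ester.
- Stereochemistry: the Sharpless epoxide (D-(−)-DIPT) fixes the absolute configuration; the Z C3=C4, Z C5=C10 and C7/C11-cis allylsilane geometries are translated into C4, C5, C10 and C9; the 13E alkene comes from trans-hydroalumination/iodination of butynediol.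

Key step: step 18

Remark: neryl acetate, the commercial acetate of nerol, is taken as the C10 building block; compounds 2–4, 6 and 7 are racemic at an epoxide carbon that step 5 removes; labdane numbering is used for open-chain compounds too.

**Route**

Step 1
Reactants: 1 neryl acetate
Product: 2 6,7-epoxyneryl acetate (racemic)
Conditions: mCPBA, NaHCO3, CH2Cl2, 0 °C
Reagents that add atoms: mCPBA, OOC(=O)c1cccc(Cl)c1
Why: Prilezhaev epoxidation should go to the electron-rich terminal alkene because the allylic acetate deactivates the C2=C3 alkene inductively, and the new centre is racemic and is cleaved away in step 5.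

Step 2
Reactants: 2 6,7-epoxyneryl acetate
Product: 3 6,7-epoxynerol (racemic)
Conditions: K2CO3, MeOH, rt
Reagents that add atoms: none
Why: Base-catalysed transesterification (methanolysis) should free the allylic alcohol without opening the trisubstituted epoxide.

Step 3
Reactants: 3 6,7-epoxynerol
Product: 4 6,7-epoxyneryl bromide (racemic)
Conditions: CBr4, PPh3, CH2Cl2, 0 °C
Reagents that add atoms: tetrabromomethane, BrC(Br)(Br)Br
Why: Appel bromination is an SN2 displacement at the primary allylic carbon under neutral conditions, so the Z alkene and the epoxide should be kept.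

Step 4
Reactants: 5 1-(trimethylsilyl)propyne; 4 6,7-epoxyneryl bromide
Product: 7 terminal enyne epoxide (racemic), via silylated enyne epoxide 6 (not isolated)
Conditions: n-BuLi, THF, −78 to −20 °C; 4, −78 to 0 °C; then TBAF, 0 °C to rt
Reagents that add atoms: none
Why: Alkylation of lithiated 1-(trimethylsilyl)propyne should occur at its propargylic carbon by SN2 on the allylic bromide (C6–C7 bond, Z alkene retained), and fluoride then cleaves the C(sp)–Si bond in the same pot.

Step 5
Reactants: 7 terminal enyne epoxide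
Product: 8 (4Z)-4-methylnon-4-en-8-ynal
Conditions: H5IO6, THF/H2O, 0 °C
Reagents that add atoms: none
Why: Periodic acid opens the epoxide and cleaves the resulting glycol (Malaprade-type cleavage) to the C3 aldehyde and acetone, leaving alkyne and Z alkene untouched and removing the racemic centre.

Step 6
Reactants: 8 (4Z)-4-methylnon-4-en-8-ynal; 9 ethyl 2-[bis(2,2,2-trifluoroethoxy)phosphoryl]propanoate
Product: 10 ethyl (2Z,6Z)-2,6-dimethylundeca-2,6-dien-10-ynoate
Conditions: 9, KHMDS, 18-crown-6, THF, −78 °C; then 8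
Reagents that add atoms: none
Why: Still–Gennari olefination with the trifluoroethyl phosphonate under dissociating conditions should give the Z α-methyl enoate, which places the future C19 carbon cis to the chain.

Step 7
Reactants: 10 ethyl (2Z,6Z)-2,6-dimethylundeca-2,6-dien-10-ynoate
Product: 11 (2Z,6Z)-2,6-dimethylundeca-2,6-dien-10-yn-1-ol
Conditions: DIBAL-H, CH2Cl2, −78 °C
Reagents that add atoms: none
Why: 1,2-Reduction of the conjugated ester by DIBAL-H should give the Z allylic alcohol without isomerisation, the terminal alkyne being inert at −78 °C.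

Step 8
Reactants: 11 (2Z,6Z)-2,6-dimethylundeca-2,6-dien-10-yn-1-ol
Product: 12 [(2R,3S)-2-methyl-3-[(3Z)-3-methyloct-3-en-7-yn-1-yl]oxiran-2-yl]methanol
Conditions: Ti(OiPr)4, D-(−)-DIPT, t-BuOOH, 4 Å MS, CH2Cl2, −20 °C
Reagents that add atoms: tert-butyl hydroperoxide, CC(C)(C)OO
Why: Sharpless asymmetric epoxidation is hydroxyl-directed, so only the allylic alkene reacts, and the D-(−)-tartrate should deliver oxygen to the face that gives the (2R,3S) epoxide (C3 S and C4 R in labdane numbering).

Step 9
Reactants: 12 epoxy alcohol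
Product: 13 TBS ether of 12
Conditions: TBSCl, imidazole, DMF, 0 °C to rt
Reagents that add atoms: tert-butyldimethylsilyl chloride, CC(C)(C)[Si](C)(C)Cl
Why: Silylation of the primary alcohol gives an ether that should withstand organolithium, cuprate and DIBAL-H and is a weakly Lewis-basic spectator next to the epoxide in step 18.

Step 10
Reactants: 13 TBS ether of 12
Product: 15 methyl alkynoate, via lithium acetylide 14 (not isolated)
Conditions: n-BuLi, THF, −78 °C; ClCO2Me, −78 to 0 °C
Reagents that add atoms: methyl chloroformate, COC(=O)Cl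
Why: Deprotonation of the terminal alkyne and acylation of the acetylide with the chloroformate should give the alkynoate (C9–C11 bond), the trisubstituted epoxide being inert to the base at −78 °C.

Step 11
Reactants: 15 methyl alkynoate; 16 (trimethylsilyl)methylmagnesium chloride
Product: 17 methyl (2E,6Z)-β-(trimethylsilylmethyl) dienoate
Conditions: 16 (2.2 equiv), CuI (1.1 equiv), THF, −30 °C; then 15, −78 °C; MeOH, −78 °C
Reagents that add atoms: none
Why: Syn carbocupration of the alkynoate adds CH2SiMe3 and copper to the same face, and protonation at −78 °C before allenoate equilibration should leave CH2SiMe3 cis to H, so that C7 is cis to the ester carbon C11.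

Step 12
Reactants: 17 dienoate
Product: 18 (2E,6Z)-dienol
Conditions: DIBAL-H, CH2Cl2, −78 °C; Rochelle salt
Reagents that add atoms: none
Why: 1,2-Reduction by DIBAL-H with a non-acidic work-up should give the allylic alcohol without loss of silicon or opening of the epoxide.

Step 13
Reactants: 18 dienol
Product: 19 (2E,6Z)-dienal
Conditions: MnO2, CH2Cl2, rt
Reagents that add atoms: none
Why: Manganese dioxide oxidation is selective for the allylic alcohol and neutral, so the enal should form without E/Z isomerisation or desilylation.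

Step 14
Reactants: 19 dienal
Product: 20 (3E,7Z)-triene
Conditions: Ph3PCH3Br, KHMDS, THF, 0 °C; then 19, −78 to 0 °C
Reagents that add atoms: methyltriphenylphosphonium bromide, C[P+](c1ccccc1)(c1ccccc1)c1ccccc1.[Br-]
Why: Wittig methylenation adds C12 faster than the ylide can deprotonate the γ-position, so the C8=C9 geometry should be retained in the 2-(silylmethyl) diene.

Step 15
Reactants: 21 but-2-yne-1,4-diol
Product: 23 (2Z)-2-iodobut-2-ene-1,4-diol, via cyclic alkenylaluminate 22 (not isolated)
Conditions: Red-Al, THF, 0 °C to rt; then I2, −78 °C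
Reagents that add atoms: iodine, II
Why: Alkoxide-directed trans-hydroalumination places aluminium cis to its own CH2O group, and iodinolysis with retention should give the iodide in which the two CH2OH groups are trans.

Step 16
Reactants: 23 (2Z)-2-iodobut-2-ene-1,4-diol
Product: 24 (2Z)-1,4-bis(TBDPS-oxy)-2-iodobut-2-ene
Conditions: TBDPSCl, imidazole, DMF, rt
Reagents that add atoms: tert-butyldiphenylsilyl chloride, CC(C)(C)[Si](Cl)(c1ccccc1)c1ccccc1
Why: Silylation of both primary alcohols gives ethers chosen to outlast the C19 TBS ether under the acid of step 21.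

Step 17
Reactants: 20 triene; 24 bis-silylated alkenyl iodide
Product: 26 acyclic Z,Z-epoxy allylsilane carrying the complete side chain, via B-alkyl-9-BBN adduct 25 (not isolated)
Conditions: 9-BBN, THF, 0 °C to rt; then 24, Pd(dppf)Cl2, AsPh3, Cs2CO3, DMF/H2O, rt
Reagents that add atoms: none
Why: 9-BBN should add anti-Markovnikov only to the monosubstituted diene terminus, and B-alkyl Suzuki–Miyaura coupling then forms C12–C13 with retention of the alkenyl iodide geometry (13E).

Step 18
Reactants: 26 acyclic Z,Z-epoxy allylsilane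
Product: 27 cis-fused 3-hydroxy bicycle with C8 methylene
Conditions: MeAlCl2 (2.5 equiv), CH2Cl2, −78 °C; Et3N/MeOH quench
Reagents that add atoms: none
Why: The Lewis acid binds the epoxide oxygen and the C4–O bond ionises as C5 of the Z C5=C10 alkene attacks C4 anti to oxygen (ring A, 6-endo-trig at the alkene), C9 of the allylsilane takes the developing C10 cation from the opposite face (ring B, 6-endo-trig), and loss of Me3Si from the β-silyl C8 cation leaves the C8=C17 methylene. The closest known reaction type is the Lewis-acid epoxide-initiated, allylsilane-terminated polyene bicyclisation, whose ring-fusion geometry follows the alkene geometry (Stork–Eschenmoser). C3 keeps its Sharpless configuration (equatorial OH) and C4 is inverted, so the epoxide substituent cis to the chain (C19) becomes axial and cis to H5. Anti addition across the Z C5=C10 alkene in a chair–chair array puts H5 and the C20 methyl cis, and C11, cis to C7 on the allylsilane, becomes axial at C9 on the methyl face. The step needs concerted chair–chair closure instead of stepwise cation equilibration or hydride shift to a C3 ketone; the fixed alkene geometries, ionisation at the tertiary C4, the strongly nucleophilic allylsilane and −78 °C favour it, and the C13=C14 alkene is deactivated by two allylic silyloxy groups and too remote from C10 to compete.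

Step 19
Reactants: 27 hydroxy bicycle
Product: 28 3-O-(imidazol-1-ylthiocarbonyl) derivative
Conditions: 1,1'-thiocarbonyldiimidazole, DMAP, toluene, 90 °C
Reagents that add atoms: 1,1'-thiocarbonyldiimidazole, S=C(n1ccnc1)n1ccnc1
Why: Thioacylation of the equatorial 3-OH without forming an alkoxide should avoid silyl migration from O19 and supplies the radical leaving group.

Step 20
Reactants: 28 thiocarbonyl derivative
Product: 29 3-deoxy bicycle
Conditions: Bu3SnH, AIBN, toluene, 110 °C
Reagents that add atoms: none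
Why: Barton–McCombie deoxygenation: stannyl radical adds to C=S, β-scission gives the secondary C3 radical and hydrogen transfer from the stannane leaves C3 as CH2.

Step 21
Reactants: 29 3-deoxy bicycle
Product: 30 C19 alcohol
Conditions: CSA (cat.), MeOH/CH2Cl2, 0 °C to rt
Reagents that add atoms: none
Why: Acid-catalysed methanolysis should remove the TBS ether much faster than the two primary TBDPS ethers, and the acid is too weak to move the exocyclic alkene.

Step 22
Reactants: 30 C19 alcohol
Product: 31 C19 aldehyde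
Conditions: Dess–Martin periodinane, NaHCO3, CH2Cl2, rt
Reagents that add atoms: none
Why: Dess–Martin oxidation converts the neopentyl alcohol into an aldehyde that has no α-hydrogen, so C4 cannot epimerise.

Step 23
Reactants: 31 C19 aldehyde
Product: 32 C19 carboxylic acid
Conditions: NaClO2, NaH2PO4, 2-methylbut-2-ene, t-BuOH/H2O, rt
Reagents that add atoms: sodium chlorite, [Na+].[O-]Cl=O
Why: Pinnick oxidation should give the acid while the scavenger removes HOCl before it can add to the two alkenes.

Step 24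
Reactants: 32 C19 carboxylic acid
Product: 33 methyl ester bis-TBDPS ether
Conditions: TMSCHN2, MeOH/toluene, 0 °C to rt
Reagents that add atoms: (trimethylsilyl)diazomethane, C[Si](C)(C)C=[N+]=[N-]
Why: O-Methylation through the protonated diazoalkane alkylates the carboxylate oxygen, so the hindrance at the axial C4 carbonyl does not matter.

Step 25
Reactants: 33 methyl ester bis-TBDPS ether
Product: 34 target CNP0282002.1
Conditions: TBAF, THF, rt
Reagents that add atoms: none
Why: Fluoride-driven desilylation should free both allylic alcohols, and the hindered tertiary methyl ester is not hydrolysed.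

**Compound list**

1 | neryl acetate, (2Z)-3,7-dimethylocta-2,6-dien-1-yl acetate | CC(C)=CCC/C(C)=C\COC(C)=O | starting material
2 | 6,7-epoxyneryl acetate, (2Z)-5-(3,3-dimethyloxiran-2-yl)-3-methylpent-2-en-1-yl acetate (racemic) | CC1(C)OC1CC/C(C)=C\COC(C)=O | intermediate
3 | 6,7-epoxynerol, (2Z)-5-(3,3-dimethyloxiran-2-yl)-3-methylpent-2-en-1-ol (racemic) | CC1(C)OC1CC/C(C)=C\CO | intermediate
4 | 6,7-epoxyneryl bromide, 3-[(3Z)-5-bromo-3-methylpent-3-en-1-yl]-2,2-dimethyloxirane (racemic) | CC1(C)OC1CC/C(C)=C\CBr | intermediate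
5 | 1-(trimethylsilyl)propyne | CC#C[Si](C)(C)C | starting material
6 | silylated enyne epoxide, [(5Z)-8-(3,3-dimethyloxiran-2-yl)-6-methyloct-5-en-1-yn-1-yl]trimethylsilane (racemic, not isolated) | C[Si](C)(C)C#CCC/C=C(/C)CCC1OC1(C)C | intermediate
7 | terminal enyne epoxide, 2,2-dimethyl-3-[(3Z)-3-methyloct-3-en-7-yn-1-yl]oxirane (racemic) | C#CCC/C=C(/C)CCC1OC1(C)C | intermediate
8 | (4Z)-4-methylnon-4-en-8-ynal | C#CCC/C=C(/C)CCC=O | intermediate
9 | ethyl 2-[bis(2,2,2-trifluoroethoxy)phosphoryl]propanoate | CCOC(=O)C(C)P(=O)(OCC(F)(F)F)OCC(F)(F)F | starting material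
10 | ethyl (2Z,6Z)-2,6-dimethylundeca-2,6-dien-10-ynoate | C#CCC/C=C(/C)CC/C=C(/C)C(=O)OCC | intermediate
11 | (2Z,6Z)-2,6-dimethylundeca-2,6-dien-10-yn-1-ol | C#CCC/C=C(/C)CC/C=C(/C)CO | intermediate
12 | [(2R,3S)-2-methyl-3-[(3Z)-3-methyloct-3-en-7-yn-1-yl]oxiran-2-yl]methanol (CH2OH cis to the chain) | C#CCC/C=C(/C)CC[C@@H]1O[C@]1(C)CO | intermediate
13 | TBS ether of 12 | C#CCC/C=C(/C)CC[C@@H]1O[C@]1(C)CO[Si](C)(C)C(C)(C)C | intermediate
14 | lithium acetylide of 13 (not isolated) | [Li]C#CCC/C=C(/C)CC[C@@H]1O[C@]1(C)CO[Si](C)(C)C(C)(C)C | intermediate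
15 | methyl (6Z)-9-[(2S,3R)-3-(TBS-oxymethyl)-3-methyloxiran-2-yl]-7-methylnon-6-en-2-ynoate | COC(=O)C#CCC/C=C(/C)CC[C@@H]1O[C@]1(C)CO[Si](C)(C)C(C)(C)C | intermediate
16 | (trimethylsilyl)methylmagnesium chloride | C[Si](C)(C)C[Mg]Cl | starting material
17 | methyl (2E,6Z)-9-[(2S,3R)-3-(TBS-oxymethyl)-3-methyloxiran-2-yl]-7-methyl-3-[(trimethylsilyl)methyl]nona-2,6-dienoate (chain carbon C7 cis to the ester) | C[Si](C)(C)C/C(CC/C=C(/C)CC[C@@H]1O[C@]1(C)CO[Si](C)(C)C(C)(C)C)=C/C(=O)OC | intermediate
18 | (2E,6Z)-dienol, the primary allylic alcohol from 17 | C[Si](C)(C)C/C(CC/C=C(/C)CC[C@@H]1O[C@]1(C)CO[Si](C)(C)C(C)(C)C)=C/CO | intermediate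
19 | (2E,6Z)-dienal, the enal from 18 | C[Si](C)(C)C/C(CC/C=C(/C)CC[C@@H]1O[C@]1(C)CO[Si](C)(C)C(C)(C)C)=C/C=O | intermediate
20 | (3E,7Z)-10-[(2S,3R)-3-(TBS-oxymethyl)-3-methyloxiran-2-yl]-8-methyl-4-[(trimethylsilyl)methyl]deca-1,3,7-triene | C[Si](C)(C)C/C(CC/C=C(/C)CC[C@@H]1O[C@]1(C)CO[Si](C)(C)C(C)(C)C)=C/C=C | intermediate
21 | but-2-yne-1,4-diol | OCC#CCO | starting material
22 | cyclic alkenylaluminate from 21 and Red-Al, simplest monomeric form (not isolated) | [Na+].COCCO[Al-]1(OCCOC)OCC=C1CO | intermediate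
23 | (2Z)-2-iodobut-2-ene-1,4-diol (I cis to C4, the two CH2OH trans) | OC/C(I)=C/CO | intermediate
24 | (2Z)-1,4-bis(TBDPS-oxy)-2-iodobut-2-ene | I/C(CO[Si](c1ccccc1)(c1ccccc1)C(C)(C)C)=C\CO[Si](c1ccccc1)(c1ccccc1)C(C)(C)C | intermediate
25 | B-alkyl-9-BBN adduct of 20, boron on C12 (not isolated) | C[Si](C)(C)C/C(CC/C=C(/C)CC[C@@H]1O[C@]1(C)CO[Si](C)(C)C(C)(C)C)=C/CCB1C2CCCC1CCC2 | intermediate
26 | key-step precursor: open-chain (3S,4R)-3,4-epoxide with 19-OTBS, Z C5=C10, C8(CH2SiMe3)=C9 with C7 cis to C11, and 13E side chain with 15,16-bis-OTBDPS | C[Si](C)(C)C/C(CC/C=C(/C)CC[C@@H]1O[C@]1(C)CO[Si](C)(C)C(C)(C)C)=C/CC/C(=C\CO[Si](c1ccccc1)(c1ccccc1)C(C)(C)C)CO[Si](c1ccccc1)(c1ccccc1)C(C)(C)C | intermediate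
27 | key-step product: (13E)-19-(TBS-oxy)-15,16-bis(TBDPS-oxy)-5β-labda-8(17),13-dien-3-ol; cis-decalin with H5, C20, C19 and C11 on one face, 3-OH equatorial and cis to C19 | C=C1CC[C@H]2[C@](C)(CC[C@H](O)[C@]2(C)CO[Si](C)(C)C(C)(C)C)[C@H]1CC/C(=C\CO[Si](c1ccccc1)(c1ccccc1)C(C)(C)C)CO[Si](c1ccccc1)(c1ccccc1)C(C)(C)C | intermediate
28 | O-(C3) 1H-imidazole-1-carbothioate of 27 | C=C1CC[C@H]2[C@](C)(CC[C@H](OC(=S)n3ccnc3)[C@]2(C)CO[Si](C)(C)C(C)(C)C)[C@H]1CC/C(=C\CO[Si](c1ccccc1)(c1ccccc1)C(C)(C)C)CO[Si](c1ccccc1)(c1ccccc1)C(C)(C)C | intermediate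
29 | 3-deoxy bicycle: (13E)-19-(TBS-oxy)-15,16-bis(TBDPS-oxy)-5β-labda-8(17),13-diene | C=C1CC[C@H]2[C@](C)(CCC[C@]2(C)CO[Si](C)(C)C(C)(C)C)[C@H]1CC/C(=C\CO[Si](c1ccccc1)(c1ccccc1)C(C)(C)C)CO[Si](c1ccccc1)(c1ccccc1)C(C)(C)C | intermediate
30 | C19 alcohol: (13E)-15,16-bis(TBDPS-oxy)-5β-labda-8(17),13-dien-19-ol | C=C1CC[C@H]2[C@](C)(CCC[C@]2(C)CO)[C@H]1CC/C(=C\CO[Si](c1ccccc1)(c1ccccc1)C(C)(C)C)CO[Si](c1ccccc1)(c1ccccc1)C(C)(C)C | intermediate
31 | C19 aldehyde of 30 | C=C1CC[C@H]2[C@](C)(CCC[C@]2(C)C=O)[C@H]1CC/C(=C\CO[Si](c1ccccc1)(c1ccccc1)C(C)(C)C)CO[Si](c1ccccc1)(c1ccccc1)C(C)(C)C | intermediate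
32 | C19 carboxylic acid | C=C1CC[C@H]2[C@](C)(CCC[C@]2(C)C(=O)O)[C@H]1CC/C(=C\CO[Si](c1ccccc1)(c1ccccc1)C(C)(C)C)CO[Si](c1ccccc1)(c1ccccc1)C(C)(C)C | intermediate
33 | methyl (13E)-15,16-bis(TBDPS-oxy)-5β-labda-8(17),13-dien-19-oate | C=C1CC[C@H]2[C@](C)(CCC[C@]2(C)C(=O)OC)[C@H]1CC/C(=C\CO[Si](c1ccccc1)(c1ccccc1)C(C)(C)C)CO[Si](c1ccccc1)(c1ccccc1)C(C)(C)C | intermediate
34 | CNP0282002.1, methyl (4S,5S,9S,10R,13E)-15,16-dihydroxylabda-8(17),13-dien-19-oate | C=C1CC[C@H]2[C@](C)(CCC[C@]2(C)C(=O)OC)[C@H]1CC/C(=C\CO)CO | target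

**Step count and risks**

Total step count: 25. Longest linear sequence: 23 steps (steps 1–14 and 17–25); steps 15–16 make the side-chain iodide.

Step 18 (key step). The cascade may be diverted before ring B closes. Ionisation at C4 is slowed by the neighbouring silyloxymethyl group and part of the Lewis acid is held by three silyl ethers. A longer-lived cation could then undergo hydride shift to a C3 ketone, lose a proton after ring A, or close stepwise with leakage towards the trans-fused isomer; the C13=C14 alkene is a further nucleophile near the C8 cation. The fallback runs the same cascade on a leaner substrate and adds the side chain afterwards; it sets out from triene 20 and comes back at 29. Hydroboration of 20 as in step 17 (adduct 25) and oxidative work-up (NaBO3) would give the homoallylic alcohol F1, and pivaloyl chloride/pyridine the pivalate F2, whose C9 arm has two carbons, no alkene and one weakly basic ester. MeAlCl2 at −78 °C should convert F2 into the hydroxy bicycle F3. Thiocarbonyldiimidazole gives the thiocarbonyl derivative F4 and Bu3SnH/AIBN the 3-deoxy pivalate F5. DIBAL-H removes the pivalate to give the alcohol F6, PPh3/imidazole/I2 gives the iodide F7, and zinc insertion (Zn, LiCl, THF) the alkylzinc iodide F8. Negishi coupling of F8 with 24 (Pd(PPh3)4) gives 29.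

Step 17. Transmetalation of the homoallylic B-alkyl-9-BBN onto the hindered, doubly allylic-oxygenated alkenylpalladium may be slow, so that protodeboronation, β-hydride elimination and reduction of the iodide compete. The fallback replaces the in situ borane by an isolated iodide and an organozinc; it sets out from 20 and comes back at 26. Adduct 25 is oxidised to the homoallylic alcohol F1 described above, and PPh3/imidazole/I2 (iodine added last at 0 °C) gives the primary iodide F9. Zinc insertion (Zn, LiCl, THF, rt) gives the alkylzinc iodide F10, which is coupled with 24 under Negishi conditions (Pd(dppf)Cl2) to give 26.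

Step 21. Discrimination between the neopentyl C19 TBS ether and the two primary allylic TBDPS ethers under acid may be incomplete, with partial loss of TBDPS, or cleavage may be so slow that the exocyclic alkene begins to migrate. The fallback exchanges the protecting groups by steric selection; it sets out from 29 and comes back at 34. TBAF removes all three silyl groups to give the triol F11. Pivaloyl chloride (2.1 equiv, pyridine, −20 to 0 °C) acylates only the two unhindered allylic alcohols and gives the bis-pivalate F12 with the axial neopentyl C19 alcohol free. Dess–Martin oxidation gives the aldehyde F13, Pinnick oxidation the acid F14 and TMSCHN2 the methyl ester F15. NaOMe in MeOH cleaves both pivalates, transesterification of the hindered methyl ester being degenerate, and gives 34.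

**Further compounds**

F1 | step 18 | homoallylic alcohol from 20 (C12 OH) | C[Si](C)(C)C/C(CC/C=C(/C)CC[C@@H]1O[C@]1(C)CO[Si](C)(C)C(C)(C)C)=C/CCO
F2 | step 18 | C12 pivalate of F1 | C[Si](C)(C)C/C(CC/C=C(/C)CC[C@@H]1O[C@]1(C)CO[Si](C)(C)C(C)(C)C)=C/CCOC(=O)C(C)(C)C
F3 | step 18 | cis-fused 3-hydroxy bicycle with C12 pivalate and 19-OTBS | C=C1CC[C@H]2[C@](C)(CC[C@H](O)[C@]2(C)CO[Si](C)(C)C(C)(C)C)[C@H]1CCOC(=O)C(C)(C)C
F4 | step 18 | O-(C3) 1H-imidazole-1-carbothioate of F3 | C=C1CC[C@H]2[C@](C)(CC[C@H](OC(=S)n3ccnc3)[C@]2(C)CO[Si](C)(C)C(C)(C)C)[C@H]1CCOC(=O)C(C)(C)C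
F5 | step 18 | 3-deoxy pivalate | C=C1CC[C@H]2[C@](C)(CCC[C@]2(C)CO[Si](C)(C)C(C)(C)C)[C@H]1CCOC(=O)C(C)(C)C
F6 | step 18 | C12 alcohol | C=C1CC[C@H]2[C@](C)(CCC[C@]2(C)CO[Si](C)(C)C(C)(C)C)[C@H]1CCO
F7 | step 18 | C12 iodide | C=C1CC[C@H]2[C@](C)(CCC[C@]2(C)CO[Si](C)(C)C(C)(C)C)[C@H]1CCI
F8 | step 18 | C12 alkylzinc iodide (not isolated) | C=C1CC[C@H]2[C@](C)(CCC[C@]2(C)CO[Si](C)(C)C(C)(C)C)[C@H]1CC[Zn]I
F9 | step 17 | open-chain C12 iodide from F1 | C[Si](C)(C)C/C(CC/C=C(/C)CC[C@@H]1O[C@]1(C)CO[Si](C)(C)C(C)(C)C)=C/CCI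
F10 | step 17 | open-chain C12 alkylzinc iodide (not isolated) | C[Si](C)(C)C/C(CC/C=C(/C)CC[C@@H]1O[C@]1(C)CO[Si](C)(C)C(C)(C)C)=C/CC[Zn]I
F11 | step 21 | triol, (13E)-5β-labda-8(17),13-diene-15,16,19-triol | C=C1CC[C@H]2[C@](C)(CCC[C@]2(C)CO)[C@H]1CC/C(=C\CO)CO
F12 | step 21 | 15,16-bis-pivalate of F11 | C=C1CC[C@H]2[C@](C)(CCC[C@]2(C)CO)[C@H]1CC/C(=C\COC(=O)C(C)(C)C)COC(=O)C(C)(C)C
F13 | step 21 | C19 aldehyde bis-pivalate | C=C1CC[C@H]2[C@](C)(CCC[C@]2(C)C=O)[C@H]1CC/C(=C\COC(=O)C(C)(C)C)COC(=O)C(C)(C)C
F14 | step 21 | C19 acid bis-pivalate | C=C1CC[C@H]2[C@](C)(CCC[C@]2(C)C(=O)O)[C@H]1CC/C(=C\COC(=O)C(C)(C)C)COC(=O)C(C)(C)C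
F15 | step 21 | C19 methyl ester bis-pivalate | C=C1CC[C@H]2[C@](C)(CCC[C@]2(C)C(=O)OC)[C@H]1CC/C(=C\COC(=O)C(C)(C)C)COC(=O)C(C)(C)C
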